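(All runs were computed for an exercise.)

A closed, stirred vessel at constant volume and temperature holds G and L. G turns to Q within minutes, L feeds Z, and Q + Z makes J, while two Q can give E and Z can leak to D.

| flask | G | L | remark | time |
|---|---|---|---|---|
| theta | 0.50 M | 1 M | run made earlier |  |
| south-west | 1.0 M | 1.00 M |  | 2.5 h |
| south | 1.0 M | 1.00 M |  | 6.0 h |

theta run (percent of the G charged)

| time / min | E / % | Q / % | J / % | G / % |
|---|---|---|---|---|
| 4.00 | 0 | 81.8 | 0.9 | 20.4 |
| 6.00 | 0 | 91.8 | 0.1 | 9.9 |
| 8.00 | 0 | 93.6 | 1.1 | 3.2 |
| 12.0 | 2.4 | 97.2 | 1.7 | 1.3 |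
| 20.0 | 0 | 95.4 | 3.1 | 0 |
| 30.0 | 1.6 | 91.4 | 6.2 | 1.2 |
| 50.0 | 2.4 | 83.0 | 15.7 | 0 |

(scatter of a reading: 1 percentage point)

- which of these there is most of at the end, counted by the G in it, south-west (G / E / J / Q)
- which of these there is most of at the end, counted by the G in it, south (G / E / J / Q)
- amount of the one of these that there is most of at the end, in percent of the G charged, south-west
- amount of the one of these that there is most of at the end, in percent of the G charged, south

- percent here means G units held: one E counts as two
- on the list of suspects stand: Z -> D; L -> Z; L <-> X; G -> Q; 2 Q -> E; Q + Z -> J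

Your number is the half-life of Q on its way to J. Take J's rise between the last two theta readings and divide it by the mean Q. That gives the share of Q taken per unit time at the Z then standing (pseudo-first-order, Z held). As a half-life, this is 2.12 h, a little shorter than 2.5 h.

The L charge matches theta's, so I carry it over. J's line, run back, starts at 16.9 min. From there I reckon Q at 48.4% in south-west, and J and E share the remainder, so in south-west Q leads J once E holds more than 3.1 percentage points. The theta run read E at 2.4% after 50.0 min, and south-west holds twice the G for longer, so I expect E to pass that mark and put Q first there. South gives Q 15.4%, less than south-west. I take that as a lowest value, since Z comes from a finite charge, and J leads there.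

The forecast says Q at 52% for south-west, “a close call”, and J at 65% for south. The flasks give Q at 48.4% in south-west and J at 53.4% in south.

    Z → D (k = 6.00 × 10⁻⁵ /s)
    L → Z (k = 3.30 × 10⁻⁴ /s)
    L ⇌ X (K = 0.550, k = 2.80 × 10⁻⁵ /s)
    G → Q (k = 0.00680 /s)
    2 Q → E (k = 1.40 × 10⁻⁵ /M/s)
    Q + Z → J (k = 1.70 × 10⁻⁴ /M/s)

The read half-life of 2.12 h belongs to the theta run, and it lengthens as Z falls, since it is the logarithm of 2 over the rate constant of Q + Z times the Z present. In south at 6.00 h, Z is 0.0948 M, which gives 12.0 h, longer than the run, and Q stands at 28.8%. In the same flask left until 15 h, Z is 0.0102 M, the half-life is 111 h, longer than that time, and Q still holds 19.3%.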